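The constants used here stand for no real mixture, and the outcome is calculated.

Coming back to this page cold, we take equal charges in baths of different temperature, and ask how much target stands in each when the clock is stopped.

| setting | amber | teal | green |
|---|---|---|---|
| substrate | 37 mM | 37 mM | 37 mM |
| coupling partner | 38.9 mM | 38.9 mM | 38.9 mM |
| temperature | 50 °C | 70 °C | 30 °C |
| time | 50 min | 50 min | 50 min |

    substrate + coupling partner → intermediate + released group (k1 = 0.0042 /M/s, Ea1 = 68.0 kJ/mol)
    target ⇌ isomer of the product B (K2 = 0.73, k2 = 4.8 × 10⁻⁴ /s, Ea2 = 110 kJ/mol, ΔH2 = −45.0 kJ/mol)
    intermediate ⇌ isomer of the product A (K3 = 2.5, k3 = 1.5 × 10⁻⁴ /s, Ea3 = 97.0 kJ/mol, ΔH3 = −21.0 kJ/mol)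
    intermediate ⇌ target (K4 = 4.6, k4 = 3.9 × 10⁻⁴ /s, Ea4 = 96.0 kJ/mol, ΔH4 = −26.0 kJ/mol)
    (constants at 50 °C)

- all constants are for 50 °C and move with temperature by the activation energies and enthalpies

- which flask leads in amount of target, in percent of the substrate charged ("all alike" within 1.5 percentage points) (amber / teal / green / all alike)
- how much target is there at the end, in percent of the substrate charged: amber
- how much target is there at the end, in percent of the substrate charged: teal
- how much target is there at the end, in percent of the substrate charged: green

In the first instants the flask holds substrate and coupling partner, and the first step starts. The substrate is the limiting reagent, at 37 mM against 38.9 mM. The charges are nearly equal, so we treat it as an equal-charge second-order run. Call u the first rate constant times the starting [coupling partner] times the time; the part reacted is then u/(1+u). In amber u is 0.490, so 32.9% of the substrate has reacted at the end.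

In the middle, what has reacted sits in a pool of intermediate, target and the two isomers. While [target] is small it grows as the forward constant of the intermediate-to-target step, 3.9 × 10⁻⁴ /s in amber, times the accumulated [intermediate]. Taking [intermediate], as a part of the charge, to rise in step with time up to u, we get the early level: u times that constant times the time, divided by two, which in amber is 28.7% of the charge.

Given time, the pool tends to equilibrium. Setting the intermediate to one in amber, target stands at 4.6, the isomer of the product A at 2.5, and the isomer of the product B at 3.36. The target's fraction of that sum is the pool share 40.1% in amber. Share times part reacted gives the equilibrium level, 13.2%. Target follows the early level first and the equilibrium level late, so we join them by a rule of thumb, adding reciprocals as for resistances in series. For amber this gives 9.04%.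

Teal has u = 2.14, so 68.2% has reacted. Its share is 44.2%, giving an equilibrium level of 30.1%. Its early level of 1006% is a formal figure, not an amount, since it carries the early rise past the charge; it stands far above the equilibrium level, so we take teal to be near equilibrium within its pool, and we get 29.3%.

Green has u = 0.0923, so 8.45% has reacted, and its share is 26.3%. Because green's relaxation half-life of intermediate and target, 4.68 h, is long against 50 min, green stays near its early level of 0.511%, which lies below its equilibrium level 2.22%. Joined, they give 0.416%. So we expect teal to lead.

The forecast named teal, with 9.3% in amber, 30.5% in teal and 0.45% in green, noting for teal that “Target and B equilibrate fast”. The simulation gives 9.10% in amber, 30.4% in teal and 0.442% in green, so teal leads.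

Of what has reacted, teal holds 43.9% as target, beside its pool share 44.2%, while amber holds 27.4%, short of 40.1%. The neighbour repeats green at 55 °C. Its u is 0.721, so 41.9% has reacted by reckoning, against 42.3% in that flask. Its share is 42.1%, its equilibrium level 17.6% and its early level 72.7%. Joined, these give 14.2%, and the flask at 55 °C holds 14.2% of target.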